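The route disconnects phenol ring A itself, not the biaryl bond. Its contiguous atoms C8(OH), C7(aryl), C6(CH3) and C5(H) are carried by a cyclobutenone, and the fused bond C4a–C8a is the double bond of a menthene made from (+)-menthone. Heating the 2-aryl-3-methyl-4-menthenylcyclobut-2-enone opens the four-membered ring to a dienylketene that closes ring A by 6π-electrocyclisation and enolises, so the crowded arene and the hindered biaryl arise fully substituted in one operation, with C1 and C4 untouched. The aryl group (ring B as its methyl ether) comes from the same menthenylstannane, and the precursor is assembled on diisopropyl squarate.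

Key step: step 13

Numbering and abbreviations: each half is numbered as a tetralin (C1 methyl, C4 isopropyl, C6 methyl, C8 oxygen); the half joined through C5 carries primes, so the biaryl bond is C7–C5'. "Menthenyl" = (3S,6R)-3-methyl-6-(propan-2-yl)cyclohex-1-en-1-yl. "ArB" = the fragment B aryl group, (5S,8R)-4-methoxy-2,5-dimethyl-8-(propan-2-yl)-5,6,7,8-tetrahydronaphthalen-1-yl.

Assumption: the target defines four stereocentres but not the sense of the hindered C7–C5' axis; the route fixes the four centres, and rotamers about the axis, if both arise, are expected to be separable at 27 or 28.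

Step 1
Reactants: 1 (+)-menthone
Product: 3 (3S,6R)-3-methyl-6-(propan-2-yl)cyclohex-1-en-1-yl trifluoromethanesulfonate, via lithium enolate 2 (not isolated)
Conditions: LiN(iPr)2 (LDA, 1.1 equiv), THF, −78 °C, ketone added to base; PhNTf2, −78 °C to rt
Reagents that add atoms: N-phenylbis(trifluoromethanesulfonimide), O=S(=O)(N(c1ccccc1)S(=O)(=O)C(F)(F)F)C(F)(F)F
Why: Kinetic deprotonation takes the unhindered CH2 rather than the isopropyl-bearing methine, so enol triflate formation from enolate 2 fixes the double bond on the methyl side and leaves both stereocentres of 1 untouched.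

Step 2
Reactants: 3 menthenyl triflate
Product: 4 trimethyl[(3S,6R)-3-methyl-6-(propan-2-yl)cyclohex-1-en-1-yl]stannane
Conditions: (Me3Sn)2, Pd(PPh3)4 (5 mol %), LiCl, THF, 65 °C
Reagents that add atoms: hexamethylditin, C[Sn](C)(C)[Sn](C)(C)C
Why: Palladium-catalysed stannylation of an enol triflate (oxidative addition of zerovalent palladium, transmetallation with the ditin, reductive elimination) replaces C–O by C–Sn without touching the two sp3 centres.

Step 3
Reactants: 4 menthenylstannane; 5 ethyl (2E)-4-bromo-3-methylbut-2-enoate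
Product: 6 ethyl (2E)-3-methyl-4-[(3S,6R)-3-methyl-6-(propan-2-yl)cyclohex-1-en-1-yl]but-2-enoate
Conditions: Pd2(dba)3 (2.5 mol %), AsPh3 (10 mol %), THF, 50 °C
Reagents that add atoms: none
Why: Stille coupling of an allylic bromide with an alkenylstannane should deliver the menthenyl group to the unsubstituted CH2 terminus of the η3-allyl palladium species, keeping the enoate conjugated; the enoate geometry is of no consequence for step 5.

Step 4
Reactants: 6 dienoate ester
Product: 7 (2E)-3-methyl-4-[(3S,6R)-3-methyl-6-(propan-2-yl)cyclohex-1-en-1-yl]but-2-enoic acid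
Conditions: LiOH, THF/MeOH/H2O, 40 °C; then 1 M HCl
Reagents that add atoms: lithium hydroxide, [Li+].[OH-]
Why: Ester saponification followed by acidification; the ring alkene and the non-enolisable stereocentres are inert to aqueous hydroxide.

Step 5
Reactants: 7 dienoic acid
Product: 12 (5R,8S)-3,8-dimethyl-5-(propan-2-yl)-5,6,7,8-tetrahydronaphthalen-1-yl acetate, via mixed anhydride 8 (not isolated), via dienylketene 9 (not isolated), via cyclohexadienone 10 (not isolated), via phenol 11 (not isolated)
Conditions: Ac2O, NaOAc, 140 °C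
Reagents that add atoms: acetic anhydride, CC(=O)OC(C)=O
Why: In the classical acetic anhydride/acetate cycloaromatisation of dienoic acids, mixed anhydride 8 loses acetic acid from the doubly allylic CH2 to give dienylketene 9, which closes by thermal 6π-electrocyclisation onto the menthene CH next to the methyl-bearing centre to give dienone 10, and this tautomerises to phenol 11, which is acetylated in the same medium; the reversible steps feed all alkene isomers through the (3Z)-ketene and both sp3 centres are spectators.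

Step 6
Reactants: 12 aryl acetate
Product: 14 (1S,4R)-8-methoxy-1,6-dimethyl-4-(propan-2-yl)-1,2,3,4-tetrahydronaphthalene, via potassium phenoxide 13 (not isolated)
Conditions: KOH (powdered), DMSO, rt; then MeI, rt
Reagents that add atoms: iodomethane, CI
Why: Hydroxide cleaves the aryl acetate (ester hydrolysis) to potassium phenoxide 13, which stays deprotonated in KOH/DMSO and is O-methylated by iodomethane in the same flask (Williamson etherification).

Step 7
Reactants: 14 aryl methyl ether
Product: 15 (1S,4R)-5-bromo-8-methoxy-1,6-dimethyl-4-(propan-2-yl)-1,2,3,4-tetrahydronaphthalene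
Conditions: NBS, MeCN, 0 °C to rt, dark
Reagents that add atoms: N-bromosuccinimide, O=C1CCC(=O)N1Br
Why: Electrophilic aromatic bromination in acetonitrile should go para to the methoxy group (C5') rather than to the ortho site wedged between methoxy and methyl, as with 3,5-dialkylanisoles.

Step 8
Reactants: 15 aryl bromide; 16 diisopropyl squarate
Product: 19 4-ArB-2,3-di(propan-2-yloxy)-4-(trimethylsilyloxy)cyclobut-2-en-1-one, via aryllithium 17 (not isolated), via lithium alkoxide 18 (not isolated)
Conditions: n-BuLi, THF, −78 °C; added to 16, THF, −78 °C; Me3SiCl, −78 °C to rt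
Reagents that add atoms: chlorotrimethylsilane, C[Si](C)(C)Cl
Why: Bromine–lithium exchange gives 17, which adds 1,2 to one squarate carbonyl, and alkoxide 18 is silylated in situ so that the second carbonyl can take methyllithium; the new quaternary centre forms without control and is destroyed in step 9.

Step 9
Reactants: 19 silylated squarate adduct
Product: 21 3-ArB-4-methylcyclobut-3-ene-1,2-dione, via carbinol 20 (not isolated)
Conditions: MeLi, THF, −78 °C; then conc. HCl, CH2Cl2, 0 °C to rt
Reagents that add atoms: methyllithium, [Li]C; water, O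
Why: 1,2-Addition of methyllithium gives carbinol 20, and acid then ionises both allylic C–O bonds in turn, each cation being captured by water at its isopropoxy-bearing terminus with loss of propan-2-ol (the standard hydrolysis of squarate bis-adducts to 3,4-disubstituted cyclobutenediones).

Step 10
Reactants: 21 cyclobutenedione
Product: 22 2-ArB-4-hydroxy-3-methylcyclobut-2-en-1-one
Conditions: LiAlH(OtBu)3, THF, −78 to −30 °C; then H2O
Reagents that add atoms: none
Why: In this carbonyl hydride reduction the bulky alkoxyaluminium hydride should attack the open carbonyl next to the methyl-bearing carbon, because the other carbonyl is screened on both faces by the twisted di-ortho-substituted aryl group; the new carbinol centre is uncontrolled and irrelevant.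

Step 11
Reactants: 22 hydroxycyclobutenone
Product: 23 2-ArB-4-chloro-3-methylcyclobut-2-en-1-one
Conditions: SOCl2, pyridine, CH2Cl2, 0 °C
Reagents that add atoms: thionyl chloride, O=S(Cl)Cl
Why: Deoxychlorination through the chlorosulfite gives the allylic chloride, whose configuration is immaterial because step 12 passes through a planar η3-oxocyclobutenyl palladium species.

Step 12
Reactants: 23 chlorocyclobutenone; 4 menthenylstannane
Product: 24 2-ArB-3-methyl-4-[(3S,6R)-3-methyl-6-(propan-2-yl)cyclohex-1-en-1-yl]cyclobut-2-en-1-one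
Conditions: PdCl2(PhCN)2 (5 mol %), P(2-furyl)3 (10 mol %), dioxane, 25–40 °C
Reagents that add atoms: none
Why: Stille coupling of a 4-chlorocyclobutenone with an alkenylstannane should form the C–C bond at the hydrogen-bearing terminus of the η3-oxocyclobutenyl palladium intermediate, placing aryl, methyl and menthenyl on C7, C6 and C5; the sp3 centre is a mixture that does not matter, and the low temperature should allow 24 to be isolated before it ring-opens.

Step 13
Reactants: 24 alkenylcyclobutenone
Product: 27 (5R,8S)-2-ArB-3,8-dimethyl-5-(propan-2-yl)-5,6,7,8-tetrahydronaphthalen-1-ol, via dienylketene 25 (not isolated), via cyclohexadienone 26 (not isolated)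
Conditions: toluene (0.01 M, degassed), 110 °C
Reagents that add atoms: none
Why: Conrotatory 4π-electrocyclic opening of the C8–C5 bond of 24 gives dienylketene 25, whose ketene carbon C8 bonds to C8a in a thermal disrotatory 6π-electrocyclisation to give dienone 26, and enolisation then aromatises ring A. This is the known thermal ring expansion of 4-alkenylcyclobut-2-enones to phenols. Ring A, the only ring formed, closes as a six-membered ring by this 6π-electrocyclisation through the new C8–C8a bond. No stereocentre is created: the sp3 carbon of 24 becomes aromatic C5, the transient C8a–H centre of 26 is erased on enolisation, and C1 and C4 are spectators with no adjacent carbonyl. The step needs the menthenyl group to turn inward so that C8 reaches C8a, and this is secured because ring opening is reversible, so opening with the group turned outward simply re-closes to 24 and material drains through the (3Z)-ketene, which also avoids the clash between the C6 methyl and the menthenyl group. Regiochemistry is not at stake because aryl, methyl and hydrogen already sit on C7, C6 and C5 of the four-membered ring, and high dilution keeps the ketene from acylating the product phenol.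

Step 14
Reactants: 27 target 8'-O-methyl ether
Product: 28 (5R,8S)-2-[(5S,8R)-4-hydroxy-2,5-dimethyl-8-(propan-2-yl)-5,6,7,8-tetrahydronaphthalen-1-yl]-3,8-dimethyl-5-(propan-2-yl)-5,6,7,8-tetrahydronaphthalen-1-ol
Conditions: BBr3, CH2Cl2, −78 to 0 °C; then H2O
Reagents that add atoms: none
Why: Lewis-acid demethylation of the aryl methyl ether with BBr3 (the free phenol is held as a borate and released on hydrolysis) should not affect the benzylic stereocentres, which do not ionise under these conditions.

Compound list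
1 | (+)-menthone, (2R,5S)-5-methyl-2-(propan-2-yl)cyclohexan-1-one | O=C1C[C@@H](C)CC[C@@H]1C(C)C | starting material
2 | lithium (3S,6R)-3-methyl-6-(propan-2-yl)cyclohex-1-en-1-olate | [Li]OC1=C[C@@H](C)CC[C@@H]1C(C)C | intermediate
3 | (3S,6R)-3-methyl-6-(propan-2-yl)cyclohex-1-en-1-yl trifluoromethanesulfonate | FC(F)(F)S(=O)(=O)OC1=C[C@@H](C)CC[C@@H]1C(C)C | intermediate
4 | trimethyl[(3S,6R)-3-methyl-6-(propan-2-yl)cyclohex-1-en-1-yl]stannane | C[Sn](C)(C)C1=C[C@@H](C)CC[C@@H]1C(C)C | intermediate
5 | ethyl (2E)-4-bromo-3-methylbut-2-enoate | CCOC(=O)/C=C(\C)CBr | starting material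
6 | ethyl (2E)-3-methyl-4-[(3S,6R)-3-methyl-6-(propan-2-yl)cyclohex-1-en-1-yl]but-2-enoate | CCOC(=O)/C=C(\C)CC1=C[C@@H](C)CC[C@@H]1C(C)C | intermediate
7 | (2E)-3-methyl-4-[(3S,6R)-3-methyl-6-(propan-2-yl)cyclohex-1-en-1-yl]but-2-enoic acid | OC(=O)/C=C(\C)CC1=C[C@@H](C)CC[C@@H]1C(C)C | intermediate
8 | acetic (2E)-3-methyl-4-menthenylbut-2-enoic anhydride | CC(=O)OC(=O)/C=C(\C)CC1=C[C@@H](C)CC[C@@H]1C(C)C | intermediate
9 | (3Z)-3-methyl-4-menthenylbuta-1,3-dien-1-one (dienylketene) | O=C=C/C(C)=C\C1=C[C@@H](C)CC[C@@H]1C(C)C | intermediate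
10 | (5R,8S)-3,8-dimethyl-5-(propan-2-yl)-6,7,8,8a-tetrahydronaphthalen-1(5H)-one (C8a unassigned) | O=C1C=C(C)C=C2C1[C@@H](C)CC[C@@H]2C(C)C | intermediate
11 | (5R,8S)-3,8-dimethyl-5-(propan-2-yl)-5,6,7,8-tetrahydronaphthalen-1-ol | Cc1cc(O)c2c(c1)[C@@H](C(C)C)CC[C@@H]2C | intermediate
12 | (5R,8S)-3,8-dimethyl-5-(propan-2-yl)-5,6,7,8-tetrahydronaphthalen-1-yl acetate | Cc1cc(OC(C)=O)c2c(c1)[C@@H](C(C)C)CC[C@@H]2C | intermediate
13 | potassium (5R,8S)-3,8-dimethyl-5-(propan-2-yl)-5,6,7,8-tetrahydronaphthalen-1-olate | Cc1cc(O[K])c2c(c1)[C@@H](C(C)C)CC[C@@H]2C | intermediate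
14 | (1S,4R)-8-methoxy-1,6-dimethyl-4-(propan-2-yl)-1,2,3,4-tetrahydronaphthalene | Cc1cc(OC)c2c(c1)[C@@H](C(C)C)CC[C@@H]2C | intermediate
15 | (1S,4R)-5-bromo-8-methoxy-1,6-dimethyl-4-(propan-2-yl)-1,2,3,4-tetrahydronaphthalene | Cc1cc(OC)c2c(c1Br)[C@@H](C(C)C)CC[C@@H]2C | intermediate
16 | diisopropyl squarate, 3,4-di(propan-2-yloxy)cyclobut-3-ene-1,2-dione | CC(C)OC1=C(OC(C)C)C(=O)C1=O | starting material
17 | ArB-lithium, [(5S,8R)-4-methoxy-2,5-dimethyl-8-(propan-2-yl)-5,6,7,8-tetrahydronaphthalen-1-yl]lithium | [Li]c1c(C)cc(OC)c2c1[C@@H](C(C)C)CC[C@@H]2C | intermediate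
18 | lithium 1-ArB-4-oxo-2,3-di(propan-2-yloxy)cyclobut-2-en-1-olate (epimer mixture) | [Li]OC1(c2c(C)cc(OC)c3c2[C@@H](C(C)C)CC[C@@H]3C)C(=O)C(OC(C)C)=C1OC(C)C | intermediate
19 | 4-ArB-2,3-di(propan-2-yloxy)-4-(trimethylsilyloxy)cyclobut-2-en-1-one (epimer mixture) | C[Si](C)(C)OC1(c2c(C)cc(OC)c3c2[C@@H](C(C)C)CC[C@@H]3C)C(=O)C(OC(C)C)=C1OC(C)C | intermediate
20 | 4-ArB-1-methyl-2,3-di(propan-2-yloxy)-4-(trimethylsilyloxy)cyclobut-2-en-1-ol (isomer mixture) | C[Si](C)(C)OC1(c2c(C)cc(OC)c3c2[C@@H](C(C)C)CC[C@@H]3C)C(C)(O)C(OC(C)C)=C1OC(C)C | intermediate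
21 | 3-ArB-4-methylcyclobut-3-ene-1,2-dione | CC1=C(c2c(C)cc(OC)c3c2[C@@H](C(C)C)CC[C@@H]3C)C(=O)C1=O | intermediate
22 | 2-ArB-4-hydroxy-3-methylcyclobut-2-en-1-one (mixture at C4 of the cyclobutenone) | CC1=C(c2c(C)cc(OC)c3c2[C@@H](C(C)C)CC[C@@H]3C)C(=O)C1O | intermediate
23 | 2-ArB-4-chloro-3-methylcyclobut-2-en-1-one (mixture at C4 of the cyclobutenone) | CC1=C(c2c(C)cc(OC)c3c2[C@@H](C(C)C)CC[C@@H]3C)C(=O)C1Cl | intermediate
24 | 2-ArB-3-methyl-4-menthenylcyclobut-2-en-1-one (mixture at the sp3 ring carbon) | O=C1C(-c2c(C)cc(OC)c3c2[C@@H](C(C)C)CC[C@@H]3C)=C(C)C1C1=C[C@@H](C)CC[C@@H]1C(C)C | intermediate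
25 | (3Z)-2-ArB-3-methyl-4-menthenylbuta-1,3-dien-1-one (dienylketene) | O=C=C(c1c(C)cc(OC)c2c1[C@@H](C(C)C)CC[C@@H]2C)/C(C)=C\C1=C[C@@H](C)CC[C@@H]1C(C)C | intermediate
26 | (5R,8S)-2-ArB-3,8-dimethyl-5-(propan-2-yl)-6,7,8,8a-tetrahydronaphthalen-1(5H)-one (C8a unassigned) | O=C1C(c2c(C)cc(OC)c3c2[C@@H](C(C)C)CC[C@@H]3C)=C(C)C=C2C1[C@@H](C)CC[C@@H]2C(C)C | intermediate
27 | (5R,8S)-2-ArB-3,8-dimethyl-5-(propan-2-yl)-5,6,7,8-tetrahydronaphthalen-1-ol (target 8'-O-methyl ether) | Cc1cc2c(c(O)c1-c1c(C)cc(OC)c3c1[C@@H](C(C)C)CC[C@@H]3C)[C@@H](C)CC[C@@H]2C(C)C | intermediate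
28 | CNP0145304.1, (5R,8S)-2-[(5S,8R)-4-hydroxy-2,5-dimethyl-8-(propan-2-yl)-5,6,7,8-tetrahydronaphthalen-1-yl]-3,8-dimethyl-5-(propan-2-yl)-5,6,7,8-tetrahydronaphthalen-1-ol | Cc1cc2c(c(O)c1-c1c(C)cc(O)c3c1[C@@H](C(C)C)CC[C@@H]3C)[C@@H](C)CC[C@@H]2C(C)C | target

Total step count: 14.
Longest linear sequence: 14 steps (1 → 3 → 4 → 6 → 7 → 12 → 14 → 15 → 19 → 21 → 22 → 23 → 24 → 27 → 28); stannane 4 re-enters at step 12.

Steps most likely to fail

Step 12. The α-branched alkenylstannane may transmetallate too slowly, so that the oxocyclobutenyl palladium intermediate decays or the temperature needed already opens 24 in an uncontrolled way. The fallback sets out from 4 and 23 and returns at 24. Tin–lithium exchange of 4 with MeLi (THF, −78 °C) gives the alkenyllithium F1, ZnCl2 converts it into the alkenylzinc chloride F2, and a Negishi coupling with 23 (Pd(PPh3)4, THF, 0 °C) forms the same C5–C4a bond at a temperature at which 24 should survive.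

Step 10. Hydride may be delivered in part to the carbonyl next to the aryl-bearing carbon (poor regioselectivity), which would exchange aryl and methyl between C7 and C6 of ring A. The fallback sets out from lithium alkoxide 18 and returns at 22, fixing the regiochemistry by construction. Alkoxide 18, made as in step 8 but not silylated, is hydrolysed with conc. HCl to the 3-ArB-4-isopropoxycyclobutenedione F3. LiAlH(OtBu)3 then reduces the carbonyl next to the isopropoxy-bearing carbon, which is both the non-vinylogous and the unhindered one, to give the hydroxycyclobutenone F4. Excess MeLi adds to the remaining vinylogous-ester carbonyl to give the diol F5 (not isolated), and dilute HCl effects the alkylative 1,3-carbonyl transposition with loss of propan-2-ol to give 22.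

Step 13. The ketene 25 may be intercepted (acylation of the product phenol, dimerisation) faster than the hindered ring closure, or closure may stall. The fallback sets out from 12 and 15 and returns at 27, making the C7–C5' bond by cross-coupling instead. Acetate 12 is cleaved (K2CO3, MeOH) to phenol 11, which is brominated ortho to the hydroxyl group (NBS, cat. i-Pr2NH, CH2Cl2) to give the bromophenol F6. Bromide 15 is converted through aryllithium 17 (n-BuLi, THF, −78 °C) and B(OiPr)3 with aqueous acid work-up into the boronic acid F7. Suzuki–Miyaura coupling of F6 and F7 (Pd(OAc)2, SPhos, K3PO4, toluene/H2O, 100 °C) should give 27.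

Further compounds
F1 | step 12 | [(3S,6R)-3-methyl-6-(propan-2-yl)cyclohex-1-en-1-yl]lithium | [Li]C1=C[C@@H](C)CC[C@@H]1C(C)C
F2 | step 12 | chloro[(3S,6R)-3-methyl-6-(propan-2-yl)cyclohex-1-en-1-yl]zinc | Cl[Zn]C1=C[C@@H](C)CC[C@@H]1C(C)C
F3 | step 10 | 3-ArB-4-(propan-2-yloxy)cyclobut-3-ene-1,2-dione | CC(C)OC1=C(c2c(C)cc(OC)c3c2[C@@H](C(C)C)CC[C@@H]3C)C(=O)C1=O
F4 | step 10 | 2-ArB-4-hydroxy-3-(propan-2-yloxy)cyclobut-2-en-1-one | CC(C)OC1=C(c2c(C)cc(OC)c3c2[C@@H](C(C)C)CC[C@@H]3C)C(=O)C1O
F5 | step 10 | 2-ArB-1-methyl-3-(propan-2-yloxy)cyclobut-2-ene-1,4-diol | CC(C)OC1=C(c2c(C)cc(OC)c3c2[C@@H](C(C)C)CC[C@@H]3C)C(C)(O)C1O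
F6 | step 13 | (5R,8S)-2-bromo-3,8-dimethyl-5-(propan-2-yl)-5,6,7,8-tetrahydronaphthalen-1-ol | Cc1cc2c(c(O)c1Br)[C@@H](C)CC[C@@H]2C(C)C
F7 | step 13 | [(5S,8R)-4-methoxy-2,5-dimethyl-8-(propan-2-yl)-5,6,7,8-tetrahydronaphthalen-1-yl]boronic acid | Cc1cc(OC)c2c(c1B(O)O)[C@@H](C(C)C)CC[C@@H]2C
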